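Clerodane numbering: ring A = C1–C5 + C10, ring B = C5–C10, side chain C11–C16, methyls C17 (on C8), C18 (on C4), C19 (on C5), C20 (on C9); α is the face of C19/C20, β the face of H-10. Endgame: the C15 icosanoate/C16 alcohol pair comes from a (13R)-16,15-lactone, and C18 with the C3=C4 bond comes from the C4 ketone of trans-decalone 17 (enol triflate, methyl coupling).
Key disconnection (biomimetic): 17 goes back to the monocyclic keto-alkene 14 by undoing the C4–C5 bond and the two clerodane 1,2-shifts (C19 from C5 back to C4, H from C10 back to C5).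
Enabling feature: in ring A the sp2 carbon C4 is bonded to the quaternary C5, whose methyl C19 is anti to H-10 across the A/B fusion. C10 is flanked in ring B by the fully substituted C9. This array is the trace of an H/Me shift pair, and C9 closes the other exits of a C10 cation.
14 comes from a Negishi coupling (C1–C10), cross metathesis plus asymmetric hydrogenation (C12–C13 bond, C13), anti allylation (C9) and asymmetric conjugate methylation (C8) of 2-methylcyclohexenone.
Ring order: ring B is carried in from 2-methylcyclohexenone. A temporary lactone ring is carried in from α-methylene-γ-butyrolactone and opened in step 11. Ring A is the only ring closed in the route and the last ring of the skeleton.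

Key step: step 8

Assumption: the acyl chain is read as icosanoyl (20 carbons), and the chiral ligands in steps 1 and 7 are taken to induce the sense drawn; if one induces the opposite sense, its enantiomer is used.

Step 1
Reactants: 1 2-methylcyclohex-2-en-1-one
Product: 3 trimethyl{[(3R)-2,3-dimethylcyclohex-1-en-1-yl]oxy}silane, via dimethylaluminium enolate 2 (not isolated)
Conditions: Me3Al, copper thiophene-2-carboxylate (2 mol%), BINOL-derived phosphoramidite ligand (4 mol%), Et2O, −30 °C; then TMSOTf, THF, −30 to 0 °C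
Reagents that add atoms: trimethylaluminium C[Al](C)C; trimethylsilyl trifluoromethanesulfonate C[Si](C)(C)OS(=O)(=O)C(F)(F)F
Why: Copper-catalysed asymmetric conjugate addition, in which the chiral ligand sets C8 (R), followed by O-silylation that stores the tetrasubstituted enolate regiospecifically.

Step 2
Reactants: 3 trimethyl{[(3R)-2,3-dimethylcyclohex-1-en-1-yl]oxy}silane
Product: 5 (2S,3R)-2,3-dimethyl-2-(prop-2-en-1-yl)cyclohexan-1-one, via lithium enolate 4 (not isolated)
Conditions: MeLi, THF, 0 °C; then allyl bromide, DMPU, −78 to 0 °C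
Reagents that add atoms: allyl bromide C=CCBr
Why: Regiospecific lithium enolate generation from the silyl enol ether and alkylation, in which the C8 methyl sits pseudoaxial to avoid A(1,2) strain, so allyl enters anti to it and C9 forms with the two methyls cis.

Step 3
Reactants: 5 (2S,3R)-2,3-dimethyl-2-(prop-2-en-1-yl)cyclohexan-1-one
Product: 7 (5R,6S)-5,6-dimethyl-6-(prop-2-en-1-yl)cyclohex-1-en-1-yl trifluoromethanesulfonate, via potassium enolate 6 (not isolated)
Conditions: KHMDS, THF, −78 °C; then PhNTf2, −78 to 0 °C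
Reagents that add atoms: N-phenylbis(trifluoromethanesulfonimide) O=S(=O)(N(c1ccccc1)S(=O)(=O)C(F)(F)F)C(F)(F)F
Why: Enol triflate formation is regiochemically unambiguous because only C5 carries α-hydrogens (C9 is quaternary), and it places the future C5=C10 double bond.

Step 4
Reactants: 8 5-chloropentan-2-one
Product: 9 5-iodopentan-2-one
Conditions: NaI, acetone, reflux
Reagents that add atoms: sodium iodide [Na+].[I-]
Why: The Finkelstein halide exchange, driven by precipitation of the chloride salt, gives an iodide that inserts zinc readily.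

Step 5
Reactants: 7 (5R,6S)-5,6-dimethyl-6-(prop-2-en-1-yl)cyclohex-1-en-1-yl trifluoromethanesulfonate; 9 5-iodopentan-2-one
Product: 11 5-[(5R,6S)-5,6-dimethyl-6-(prop-2-en-1-yl)cyclohex-1-en-1-yl]pentan-2-one, via (4-oxopentyl)zinc iodide 10 (not isolated)
Conditions: 9, Zn dust, LiCl, THF, 25–40 °C; then 7, Pd(OAc)2 (3 mol%), SPhos (6 mol%), THF/NMP, 50 °C
Reagents that add atoms: none
Why: Negishi sp2–sp3 coupling forms the crowded C1–C10 bond at an sp2 carbon, and the alkylzinc iodide tolerates its own ketone, so no protecting group is needed.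

Step 6
Reactants: 11 5-[(5R,6S)-5,6-dimethyl-6-(prop-2-en-1-yl)cyclohex-1-en-1-yl]pentan-2-one; 12 3-methylideneoxolan-2-one (α-methylene-γ-butyrolactone)
Product: 13 (3E)-3-{2-[(1S,6R)-1,6-dimethyl-2-(4-oxopentyl)cyclohex-2-en-1-yl]ethylidene}oxolan-2-one
Conditions: second-generation Hoveyda–Grubbs catalyst (5 mol%), 2,6-dichloro-1,4-benzoquinone (10 mol%), 12 (3 equiv), CH2Cl2, 40 °C
Reagents that add atoms: none
Why: Cross metathesis of the terminal allyl group with the methylene lactone should give the (E)-alkylidene lactone, because the hindered trisubstituted ring alkene does not take part and the quinone suppresses double-bond migration.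

Step 7
Reactants: 13 (3E)-3-{2-[(1S,6R)-1,6-dimethyl-2-(4-oxopentyl)cyclohex-2-en-1-yl]ethylidene}oxolan-2-one
Product: 14 (3R)-3-{2-[(1S,6R)-1,6-dimethyl-2-(4-oxopentyl)cyclohex-2-en-1-yl]ethyl}oxolan-2-one
Conditions: H2 (100 atm), Ru2Cl4[(S)-BINAP]2(NEt3) (1 mol%), CH2Cl2, 50 °C
Reagents that add atoms: none
Why: BINAP–ruthenium asymmetric hydrogenation of an (E)-α-alkylidene-γ-butyrolactone sets C13 (R) by catalyst control through carbonyl chelation, and it leaves the unfunctionalised ring alkene and the simple ketone untouched.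

Step 8
Reactants: 14 (3R)-3-{2-[(1S,6R)-1,6-dimethyl-2-(4-oxopentyl)cyclohex-2-en-1-yl]ethyl}oxolan-2-one
Product: 17 (3R)-3-{2-[(1S,2R,4aR,8aR)-1,2,4a-trimethyl-5-oxodecahydronaphthalen-1-yl]ethyl}oxolan-2-one, via C10 cation zwitterion 15 (not isolated), via C5 cation zwitterion 16 (not isolated)
Conditions: MeAlCl2 (4 equiv, hexanes), CH2Cl2 (0.01 M), −78 to 0 °C; aq. Rochelle salt
Reagents that add atoms: none
Why: Proposed new method: MeAlCl2 binds the C4 ketone, C5 of the ring-B alkene attacks it through a chair (6-endo-trig at the alkene, 6-exo-trig at the carbonyl) and closes ring A to the tertiary C10 cation/aluminium alkoxide zwitterion 15; H-5 then shifts suprafacially to C10 (16) and the axial methyl on C4 shifts to C5 on the opposite face, which collapses the charge pair to the C4 ketone and copies the two shifts that turn the halimanyl into the clerodanyl cation in the presumed biosynthesis. The closest known reaction type is the alkylaluminium-dichloride-induced Prins cyclisation of unsaturated aldehydes and ketones, whose 1,3-zwitterions end in a ketone after two consecutive 1,2-hydride or alkyl shifts, together with the Prins–pinacol reaction; what has not been shown is this ring size with methyl migration to an angular position of a decalin. C10 and C5 are set relative to each other by the mechanism, since hydride enters C10 on the face it left at C5 and methyl enters C5 on the other face, which can only give the trans fusion with H-10 anti to C19. Their sense relative to C8 and C9 should be fixed at the first irreversible event, the methyl shift, because addition and hydride shift are reversible: closure on the ring-B face anti to the C9 side chain leads to a chair–chair array with the C8 methyl and the side chain equatorial, whereas closure on the other face would put both axial. The step needs the shifts to beat proton loss, and the fully substituted C9 secures this because it offers the alkoxide no allylic hydrogen for an ene-type exit and leaves H-5 as the aligned migrating group, while excess MeAlCl2 keeps the alkoxide non-basic and C5, being a ring-B carbon, becomes a tertiary cation. It also needs methyl rather than the C3–C4 ring bond to migrate, which the chair secures by placing the bulky O–Al group equatorial and the methyl axial, parallel to the empty orbital at C5.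

Step 9
Reactants: 17 (3R)-3-{2-[(1S,2R,4aR,8aR)-1,2,4a-trimethyl-5-oxodecahydronaphthalen-1-yl]ethyl}oxolan-2-one
Product: 18 C4 enol triflate of 17 (C3=C4 double bond, OTf on C4; C5, C8, C9, C10 and C13 as in 17)
Conditions: Tf2O, 2,6-di-tert-butyl-4-methylpyridine, CH2Cl2, 0 °C to rt
Reagents that add atoms: trifluoromethanesulfonic anhydride O=S(=O)(OS(=O)(=O)C(F)(F)F)C(F)(F)F
Why: Vinyl triflate formation with triflic anhydride and a hindered pyridine gives one regioisomer because only C3 carries α-hydrogens, and the non-nucleophilic weak base does not touch the epimerisable C13–H of the lactone.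

Step 10
Reactants: 18 C4 enol triflate of 17
Product: 19 (3R)-3-{2-[(1S,2R,4aR,8aR)-1,2,4a,5-tetramethyl-1,2,3,4,4a,7,8,8a-octahydronaphthalen-1-yl]ethyl}oxolan-2-one
Conditions: Me2Zn, PdCl2(dppf) (5 mol%), THF, 60 °C
Reagents that add atoms: dimethylzinc C[Zn]C
Why: Negishi methylation of the vinyl triflate installs C18 with the C3=C4 bond fixed in place by the triflate, and the lactone is inert to the organozinc.

Step 11
Reactants: 19 (3R)-3-{2-[(1S,2R,4aR,8aR)-1,2,4a,5-tetramethyl-1,2,3,4,4a,7,8,8a-octahydronaphthalen-1-yl]ethyl}oxolan-2-one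
Product: 20 (2R)-4-hydroxy-N-methoxy-N-methyl-2-{2-[(1S,2R,4aR,8aR)-1,2,4a,5-tetramethyl-1,2,3,4,4a,7,8,8a-octahydronaphthalen-1-yl]ethyl}butanamide
Conditions: MeNHOMe·HCl, AlMe3, CH2Cl2, 0 °C to rt; used at once
Reagents that add atoms: N,O-dimethylhydroxylamine hydrochloride CNOC.Cl
Why: Aluminium-amide (Weinreb) aminolysis opens the temporary lactone ring, frees only the C15 hydroxyl and keeps C16 at the acid level, so the two primary oxygens are told apart without protecting groups and C13 is not touched.

Step 12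
Reactants: 20 (2R)-4-hydroxy-N-methoxy-N-methyl-2-{2-[(1S,2R,4aR,8aR)-1,2,4a,5-tetramethyl-1,2,3,4,4a,7,8,8a-octahydronaphthalen-1-yl]ethyl}butanamide; 21 icosanoic acid
Product: 22 (3R)-3-[methoxy(methyl)carbamoyl]-5-[(1S,2R,4aR,8aR)-1,2,4a,5-tetramethyl-1,2,3,4,4a,7,8,8a-octahydronaphthalen-1-yl]pentyl icosanoate
Conditions: EDC·HCl, DMAP, CH2Cl2, 0 °C to rt
Reagents that add atoms: none
Why: Steglich-type carbodiimide esterification acylates the only free hydroxyl (C15) and at the same time blocks re-lactonisation.

Step 13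
Reactants: 22 (3R)-3-[methoxy(methyl)carbamoyl]-5-[(1S,2R,4aR,8aR)-1,2,4a,5-tetramethyl-1,2,3,4,4a,7,8,8a-octahydronaphthalen-1-yl]pentyl icosanoate
Product: 24 (3R)-3-(hydroxymethyl)-5-[(1S,2R,4aR,8aR)-1,2,4a,5-tetramethyl-1,2,3,4,4a,7,8,8a-octahydronaphthalen-1-yl]pentyl icosanoate, via C16 aldehyde 23 (not isolated)
Conditions: Cp2Zr(H)Cl (1.6 equiv), THF, rt, 20 min; then NaBH4, MeOH, 0 °C
Reagents that add atoms: none
Why: Cp2Zr(H)Cl reduces the tertiary amide to the aldehyde faster than it touches an ester or a hindered trisubstituted alkene, and immediate borohydride reduction gives the C16 alcohol before C13 can epimerise.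

Compound list
1 | 2-methylcyclohex-2-en-1-one | CC1=CCCCC1=O | starting material
2 | dimethylaluminium (3R)-2,3-dimethylcyclohex-1-en-1-olate | CC1=C(O[Al](C)C)CCC[C@H]1C | intermediate
3 | trimethyl{[(3R)-2,3-dimethylcyclohex-1-en-1-yl]oxy}silane | CC1=C(O[Si](C)(C)C)CCC[C@H]1C | intermediate
4 | lithium (3R)-2,3-dimethylcyclohex-1-en-1-olate | CC1=C([O-])CCC[C@H]1C.[Li+] | intermediate
5 | (2S,3R)-2,3-dimethyl-2-(prop-2-en-1-yl)cyclohexan-1-one (allyl trans to the C3 methyl) | C=CC[C@@]1(C)[C@H](C)CCCC1=O | intermediate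
6 | potassium (5R,6S)-5,6-dimethyl-6-(prop-2-en-1-yl)cyclohex-1-en-1-olate | C=CC[C@@]1(C)[C@H](C)CCC=C1[O-].[K+] | intermediate
7 | (5R,6S)-5,6-dimethyl-6-(prop-2-en-1-yl)cyclohex-1-en-1-yl trifluoromethanesulfonate | C=CC[C@@]1(C)[C@H](C)CCC=C1OS(=O)(=O)C(F)(F)F | intermediate
8 | 5-chloropentan-2-one | CC(=O)CCCCl | starting material
9 | 5-iodopentan-2-one | CC(=O)CCCI | intermediate
10 | (4-oxopentyl)zinc iodide | CC(=O)CCC[Zn]I | intermediate
11 | 5-[(5R,6S)-5,6-dimethyl-6-(prop-2-en-1-yl)cyclohex-1-en-1-yl]pentan-2-one | C=CC[C@@]1(C)[C@H](C)CCC=C1CCCC(C)=O | intermediate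
12 | 3-methylideneoxolan-2-one (α-methylene-γ-butyrolactone) | C=C1CCOC1=O | starting material
13 | (3E)-3-{2-[(1S,6R)-1,6-dimethyl-2-(4-oxopentyl)cyclohex-2-en-1-yl]ethylidene}oxolan-2-one | O=C1OCC/C1=C\C[C@@]2(C)[C@H](C)CCC=C2CCCC(C)=O | intermediate
14 | (3R)-3-{2-[(1S,6R)-1,6-dimethyl-2-(4-oxopentyl)cyclohex-2-en-1-yl]ethyl}oxolan-2-one | O=C1OCC[C@H]1CC[C@@]2(C)[C@H](C)CCC=C2CCCC(C)=O | intermediate
15 | C10 carbocation/C4 O-aluminate zwitterion (H-5 β, C4 methyl α-axial, O–Al equatorial) | O=C1OCC[C@H]1CC[C@@]2(C)[C@H](C)CC[C@H]3[C+]2CCC[C@]3(C)O[Al-](C)(Cl)Cl | intermediate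
16 | C5 carbocation/C4 O-aluminate zwitterion (H-10 β) | O=C1OCC[C@H]1CC[C@@]2(C)[C@H](C)CC[C+]3[C@@H]2CCC[C@]3(C)O[Al-](C)(Cl)Cl | intermediate
17 | (3R)-3-{2-[(1S,2R,4aR,8aR)-1,2,4a-trimethyl-5-oxodecahydronaphthalen-1-yl]ethyl}oxolan-2-one (trans-decalone, 4-oxo-18-norclerodan-16,15-olide) | O=C1OCC[C@H]1CC[C@@]2(C)[C@H](C)CC[C@@]3(C)C(=O)CCC[C@H]23 | intermediate
18 | C4 enol triflate of 17 (C3=C4) | O=C1OCC[C@H]1CC[C@@]2(C)[C@H](C)CC[C@@]3(C)C(OS(=O)(=O)C(F)(F)F)=CCC[C@H]23 | intermediate
19 | (3R)-3-{2-[(1S,2R,4aR,8aR)-1,2,4a,5-tetramethyl-1,2,3,4,4a,7,8,8a-octahydronaphthalen-1-yl]ethyl}oxolan-2-one (clerod-3-en-16,15-olide) | O=C1OCC[C@H]1CC[C@@]2(C)[C@H](C)CC[C@@]3(C)C(C)=CCC[C@H]23 | intermediate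
20 | (2R)-4-hydroxy-N-methoxy-N-methyl-2-{2-[(1S,2R,4aR,8aR)-1,2,4a,5-tetramethyl-1,2,3,4,4a,7,8,8a-octahydronaphthalen-1-yl]ethyl}butanamide | CON(C)C(=O)[C@@H](CCO)CC[C@@]1(C)[C@H](C)CC[C@@]2(C)C(C)=CCC[C@H]12 | intermediate
21 | icosanoic acid (arachidic acid) | CCCCCCCCCCCCCCCCCCCC(=O)O | starting material
22 | (3R)-3-[methoxy(methyl)carbamoyl]-5-[(1S,2R,4aR,8aR)-1,2,4a,5-tetramethyl-1,2,3,4,4a,7,8,8a-octahydronaphthalen-1-yl]pentyl icosanoate | CCCCCCCCCCCCCCCCCCCC(=O)OCC[C@H](C(=O)N(C)OC)CC[C@@]1(C)[C@H](C)CC[C@@]2(C)C(C)=CCC[C@H]12 | intermediate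
23 | (3R)-3-formyl-5-[(1S,2R,4aR,8aR)-1,2,4a,5-tetramethyl-1,2,3,4,4a,7,8,8a-octahydronaphthalen-1-yl]pentyl icosanoate | CCCCCCCCCCCCCCCCCCCC(=O)OCC[C@H](C=O)CC[C@@]1(C)[C@H](C)CC[C@@]2(C)C(C)=CCC[C@H]12 | intermediate
24 | (3R)-3-(hydroxymethyl)-5-[(1S,2R,4aR,8aR)-1,2,4a,5-tetramethyl-1,2,3,4,4a,7,8,8a-octahydronaphthalen-1-yl]pentyl icosanoate | CCCCCCCCCCCCCCCCCCCC(=O)OCC[C@H](CO)CC[C@@]1(C)[C@H](C)CC[C@@]2(C)C(C)=CCC[C@H]12 | target

Total step count: 13. Longest linear sequence: 12 (steps 1–3 and 5–13).

Steps most likely to fail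

Step 8. Several processes could compete with the cascade:
- proton loss from the C10 or C5 cation before the shifts are complete;
- migration of the C3–C4 ring bond (ring contraction) instead of methyl;
- poor facial selectivity of the closure relative to C8 and C9.

The fallback uses known reactions only, sets out from 14 and comes back at 17. mCPBA epoxidises the ring-B alkene of 14 to the 5α,10α-epoxide F1; either epoxide face serves, because C10 is equilibrated afterwards. LiClO4 in hot toluene rearranges F1 by hydride shift (Meinwald rearrangement) to the C5 ketone, and DBU equilibrates C10 to the epimer with the equatorial chain, the 4,5-seco-4,5-dione F2. Low-valent titanium (TiCl3(DME)1.5, Zn–Cu couple, DME, reflux, high dilution) couples the two carbonyl carbons in an intramolecular McMurry reaction. This closes ring A as the tetrasubstituted C4=C5 alkene F3. mCPBA should attack F3 on the face anti to the axial C20 methyl and give the 4β,5β-epoxide F4. BF3·OEt2 at −78 °C opens the C5–O bond, and the methyl on C4 migrates to C5 anti to the leaving oxygen, which gives 17.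

Step 5. Oxidative addition and transmetalation may be slow at the triflate next to the quaternary C9, so reduction of the triflate or protonation of the zinc reagent could take over. The fallback replaces cross-coupling by polar alkylation of a vinyllithium; it sets out from 5 and comes back at 11. Ketone 5 is condensed with 2,4,6-triisopropylbenzenesulfonylhydrazide to the 2,4,6-triisopropylbenzenesulfonylhydrazone F5. n-BuLi (2.2 equiv, THF/TMEDA, −78 to 0 °C, Shapiro reaction) converts F5 into the vinyllithium F6. F6 is alkylated with the iodo ketal F7, made from 9 with ethylene glycol and TsOH, to give the ketal F8. Aqueous HCl in THF then frees the ketone and gives 11.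

Step 11. The α-branched lactone may open incompletely, and the hydroxy amide may close back to the lactone during isolation. The fallback sets out from 19 and comes back at 24. LiAlH4 reduces 19 to the 15,16-diol F9. Immobilised Candida antarctica lipase B with 21 (toluene, molecular sieves, 45 °C) should then esterify regioselectively the less hindered C15 hydroxyl, which lies two carbons from the branch point, to give 24.

Further compounds
F1 | step 8 | 5α,10α-epoxide of 14 | O=C1OCC[C@H]1CC[C@@]2(C)[C@H](C)CC[C@@H]3O[C@]23CCCC(C)=O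
F2 | step 8 | 4,5-seco-4,5-dione (C5 ketone in ring B, H-10 β, 4-oxopentyl chain equatorial) | O=C1OCC[C@H]1CC[C@@]2(C)[C@H](C)CCC(=O)[C@@H]2CCCC(C)=O
F3 | step 8 | 19-norclerod-4(5)-en-16,15-olide (tetrasubstituted C4=C5 alkene, H-10 β) | O=C1OCC[C@H]1CC[C@@]2(C)[C@H](C)CCC3=C(C)CCC[C@H]23
F4 | step 8 | 4β,5β-epoxide of F3 | O=C1OCC[C@H]1CC[C@@]2(C)[C@H](C)CC[C@@]34O[C@@]4(C)CCC[C@H]23
F5 | step 5 | 2,4,6-triisopropylbenzenesulfonylhydrazone of 5 | C=CC[C@@]1(C)[C@H](C)CCC/C1=N\NS(=O)(=O)c2c(C(C)C)cc(C(C)C)cc2C(C)C
F6 | step 5 | [(5R,6S)-5,6-dimethyl-6-(prop-2-en-1-yl)cyclohex-1-en-1-yl]lithium | C=CC[C@@]1(C)[C@H](C)CCC=C1[Li]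
F7 | step 5 | 2-(3-iodopropyl)-2-methyl-1,3-dioxolane | CC1(CCCI)OCCO1
F8 | step 5 | ethylene ketal of 11 | C=CC[C@@]1(C)[C@H](C)CCC=C1CCCC2(C)OCCO2
F9 | step 11 | (13R)-clerod-3-ene-15,16-diol | OCC[C@H](CO)CC[C@@]1(C)[C@H](C)CC[C@@]2(C)C(C)=CCC[C@H]12
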